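(The data stem from a simulated flask for an exercise, noise included.)

In a one-step world substrate meets partner mole for mole, so equal charges promise 100% of target. Yet the larch run, with 1.8 M of substrate and 1.8 M of partner, reads 90.5% at 50.0 min.

| flask | substrate | partner | protic impurity | remark | time |
|---|---|---|---|---|---|
| ash | 1.8 M | 2.5 M | 0.36 M | run made earlier |  |
| larch | 1.8 M | 1.8 M | 0.18 M | run made earlier |  |
| flask | 1.8 M | 1.80 M | 0.360 M |  | 80 min |

| run | time / min | target / % |
|---|---|---|
| ash | 8.00 | 100.4 |
| ash | 15.0 | 99.9 |
| ash | 25.0 | 99.9 |
| ash | 50.0 | 100.0 |
| ash | 90.0 | 99.8 |
| larch | 8.00 | 89.7 |
| larch | 15.0 | 89.5 |
| larch | 25.0 | 90.4 |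
| larch | 50.0 | 90.5 |
| larch | 90.0 | 89.8 |

(each reading ± 0.3 percentage points)

- the analysis behind the earlier runs scatters by 0.3 percentage points, standard deviation
- the reaction counts as stopped when no species that holds the substrate changes by six tenths of a point or more over the second half of the time

- which holds at 80 min: what has brought the reaction to rest, or that it has not come to rest (it is still moving / forward and back rates have come level / all of the substrate has reacted / the partner has run out first)
- amount of target at 80 min, in percent of the substrate charged
- amount of target if the flask were left three thousand times as long, in percent of the substrate charged

Keep a ledger of the partner, mole by mole, and work with the fraction of substrate left. The larch shortfall has the size of its impurity, 0.18 M being 10.0% of its substrate, so enter the impurity as a debit of one partner per mole. The ash run agrees: its 2.5 M of partner, once 0.36 M of impurity is taken off, stands at 2.14 M, more than its 1.8 M of substrate, and it reads 100.0%. Both runs lie flat from 8.00 min to 90.0 min within the scatter, so the ledger needs no clock.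

Now open the books of the flask with 1.80 M of partner. Enter 0.360 M against the impurity. What stands over, 1.44 M, is the working partner: the charge of partner less the charge of impurity. Spend it on the 1.8 M of substrate; it is less than that substrate, which makes partner the limiting reagent. The fraction of substrate left in the flask is 20.0%, so expect 80.0% of target, at 80 min and after the long wait alike, with the partner stopping the reaction.

The forecast says that the partner has run out first, with 80% of target at the time asked and 80% after the long wait, holding that “the impurity destroys partner one-for-one”. The flask gives this: the partner has run out first, with 80.0% at the time asked and 80.0% after the long wait.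

    substrate + partner + released group → target + 2 released group (k = 0.0340 /M²/s)
    partner + protic impurity → quenched reagent (k = 0.0530 /M/s)
    substrate + partner → target + released group (k = 2.00 × 10⁻⁵ /M/s)

Read the closed books of the flask at 80.0 min: partner stands at 0%, the debit at 0.360 M of quenched reagent, and the 1.44 M of working partner at 1.44 M of released group, while 20.0% of the substrate stays unreacted. Now raise the protic impurity to 0.90 M in the neighbouring flask. Its working partner is 0.900 M, which is 50.0% of the substrate. That neighbouring flask gives 50.0% of target, with 50.0% of the substrate unreacted at 80.0 min.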